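All runs were computed for an exercise; scatter was added.

**Start.** Time first: Sunday's flask makes 20.8 % target in 12.0 min on 0.24 M of coupling partner. Monday's flask, asked about at 20 h, carries twice that partner, so I take its start twice as steep. At that slope it reaches 74.1 % in 21.6 min.

in all of them: substrate 0.50 M

| flask | coupling partner | remark | time |
|---|---|---|---|
| Monday's | 0.475 M | the very flask that is asked about, followed so far |  |
| Sunday's | 0.24 M | run made earlier |  |
| flask | 0.475 M |  | 20 h |

- Monday's (time / h: target / %, substrate / %): 2.50: 71.0, 21.1; 8.00: 74.4, 21.0; 12.0: 74.4, 20.4; 20.0: 74.1, 20.2
- Sunday's (time / min: target / %, substrate / %): 12.0: 20.8, 79.7; 25.0: 29.0, 66.9; 40.0: 36.3, 62.4; 50.0: 37.9, 60.1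

(scatter of a reading: 1 percentage point)

- zeta: at 20 h add coupling partner, 50.0 % of the amount charged, then wait 40 h
- gamma: at 20 h add substrate, 50.0 % of the amount charged, then wait 40 h
- theta: change nothing and wait 40 h more

* target, in percent of the substrate first charged, at 20 h
* the option that brings most further target ("none" if no option brings more than 2 percentage points) (zeta / gamma / theta / none)
* target present, in percent of the substrate first charged, after zeta
* target present, in percent of the substrate first charged, after gamma

- what is added takes up no volume worth counting
- a reading or a percentage of target counts all its forms, free or not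

**Knee and level.** Monday's first reading, 71.0 % at 2.50 h, lies close to that level, so the knee comes earlier. My level is 74.3 %. If partner went one per substrate, Monday's flask would keep 0.0760 M of it. At Sunday's pace that partner has a lifetime of 2.28 h. About 5.26 lifetimes pass after 8.00 h, yet substrate moves only from 21.0 % to 20.2 %.

**Partner price.** So I treat partner as the limiting reagent and define the partner price, partner charged per substrate used: 1.19. On Sunday's charge this price buys 40.3 % of the substrate, and 39.9 % is used at 50.0 min.

**My reckoning.** Zeta adds 0.237 M, which buys 39.9 % of the substrate charge, more than the 20.2 % left. Target per substrate used reads 92.9 %, so I expect about that much target after zeta. Gamma and theta add no partner, so I expect the level to hold.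

**The forecast.** It gives 74.3 %, 85.5 % after zeta and 83 % after gamma, and chooses zeta: “Zeta pays off under two of the three explanations”. On gamma it differs from my reckoning.

**Result.** The flask holds 74.6 % at 20 h, 92.9 % after zeta and 74.6 % after gamma; zeta brings 18 percentage points.

    substrate + coupling partner → target (k = 0.00190 M⁻¹ s⁻¹)
    substrate + coupling partner → isomer of the product (k = 1.45 × 10⁻⁴ M⁻¹ s⁻¹)
    2 coupling partner → homo dimer (k = 2.75 × 10⁻⁴ M⁻¹ s⁻¹)
    crystals ⇌ target, rate k4*(cs4 - [target]) while solid is left; crystals form when [target] > cs4 (solubility = 0.210 M, k = 0.0175 s⁻¹)

**Partner balance.** At 20.0 h coupling partner stands at 0 % beside homo dimer 0.0369 M, which holds 0.0738 M of partner. At the price, the 20 % of substrate left costs 0.118 M, less than zeta's addition. At the price, a neighbouring flask with 0.12 M of partner buys 20.2 % of its substrate charge, and that flask uses 23.2 % by 20.0 h.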